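The δ-lactone (ring B) is read as one molecule of CO2 inserted between aryl carbon C8a and the dienylic stereocentre C3. In one flask, an open-chain (S)-configured 1-(2-bromo-3-methoxyphenyl)nonadeca-3,5-dien-2-ol undergoes bromine–lithium exchange and carboxylation (C8a–C1); the new carboxylate oxygen then displaces the Mitsunobu-activated C3 hydroxyl with inversion (O2–C3), closing ring B and fixing (R)-C3. The step exploits the ortho relationship between C8a and the C4a side chain, which lets the carboxylate reach C3 through a six-membered transition state, and the flanking C8 oxygen, which blocks acyl-type closure. The precursor comes from tetradecanal, a phosphonocrotonate and a benzylic Grignard reagent; O-demethylation ends the route.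

Key step: step 6

Remark: atoms are numbered as in isochroman-1-one (C1 carbonyl, O2, C3 stereocentre, C4, C4a, C5–C8 with the oxygen on C8, C8a); ring A is the arene, ring B the lactone. The target is (R) at C3 with a (1E,3E)-heptadeca-1,3-dienyl chain.

Step 1
Reactants: 1 2-bromo-3-methylanisole
Product: 2 2-bromo-1-(bromomethyl)-3-methoxybenzene
Conditions: NBS (1.05 equiv), AIBN (2,2'-azobis(2-methylpropionitrile), 5 mol %), PhCF3, 80 °C
Reagents that add atoms: N-bromosuccinimide, O=C1CCC(=O)N1Br
Why: Wohl–Ziegler radical bromination is selective for the benzylic C–H bonds of the only methyl group, and the low Br2 concentration in a non-polar solvent keeps electrophilic bromination of the bromine-deactivated anisole ring minor.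

Step 2
Reactants: 3 tetradecanal; 4 triethyl 4-phosphonocrotonate
Product: 5 ethyl (2E,4E)-octadeca-2,4-dienoate
Conditions: 4, LiN(SiMe3)2 (1.1 equiv), THF, −78 °C; then 3, −78 °C → rt
Reagents that add atoms: none
Why: Vinylogous Horner–Wadsworth–Emmons olefination: the lithiated phosphonocrotonate adds to the aldehyde through its phosphorus-bearing carbon and eliminates phosphate to give mainly the E alkene, while the E alkene already present is retained.

Step 3
Reactants: 5 ethyl (2E,4E)-octadeca-2,4-dienoate
Product: 6 (2E,4E)-N-methoxy-N-methyloctadeca-2,4-dienamide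
Conditions: MeNHOMe·HCl (2.0 equiv), iPrMgCl (4.0 equiv), THF, −20 °C → 0 °C
Reagents that add atoms: N,O-dimethylhydroxylamine hydrochloride, CNOC.Cl
Why: Weinreb amide formation by aminolysis of the ester with the chloromagnesium amide of N,O-dimethylhydroxylamine, which should attack the ester carbonyl faster than it adds in conjugate fashion at −20 °C.

Step 4
Reactants: 2 2-bromo-1-(bromomethyl)-3-methoxybenzene; 6 (2E,4E)-N-methoxy-N-methyloctadeca-2,4-dienamide
Product: 8 (3E,5E)-1-(2-bromo-3-methoxyphenyl)nonadeca-3,5-dien-2-one, via benzylic Grignard reagent 7 (not isolated)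
Conditions: 2, Mg turnings (1.5 equiv), Et2O, 0 °C; then 6 (0.8 equiv), THF, −78 °C → 0 °C; aq NH4Cl
Reagents that add atoms: none
Why: Weinreb ketone synthesis: magnesium inserts into the benzylic C–Br bond much faster than into the aryl C–Br bond (as in the standard preparation of 2-bromobenzylmagnesium bromide), and the chelated tetrahedral adduct of the 1,2-addition survives until work-up, so the ketone is not attacked twice.

Step 5
Reactants: 8 (3E,5E)-1-(2-bromo-3-methoxyphenyl)nonadeca-3,5-dien-2-one
Product: 9 (2S,3E,5E)-1-(2-bromo-3-methoxyphenyl)nonadeca-3,5-dien-2-ol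
Conditions: (R)-Me-CBS oxazaborolidine [(R)-1-methyl-3,3-diphenyltetrahydro-1H,3H-pyrrolo[1,2-c][1,3,2]oxazaborole] (0.2 equiv), catecholborane (1.5 equiv), toluene, −78 °C; aq NaOH work-up
Reagents that add atoms: none
Why: Corey–Bakshi–Shibata reduction: the ketone should bind the (R)-oxazaborolidine–borane complex with its conjugated dienyl group as the large substituent, so hydride is delivered to the face that gives the (S)-carbinol (mirror image of the known (S)-catalyst/enone sense), while catecholborane at −78 °C leaves the diene and the aryl bromide untouched.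

Step 6
Reactants: 9 (2S,3E,5E)-1-(2-bromo-3-methoxyphenyl)nonadeca-3,5-dien-2-ol
Product: 13 (3R)-3-[(1E,3E)-heptadeca-1,3-dien-1-yl]-8-methoxyisochroman-1-one, via dilithio species 10 (not isolated), via dilithium carboxylate carbonate 11 (not isolated), via hydroxy acid 12 (not isolated)
Conditions: n-BuLi (2.1 equiv), THF, −78 °C, 15 min; CO2 (gas), −78 → −20 °C; Ar purge; MsOH (2.0 equiv), −78 °C; PPh3 (1.5 equiv), DIAD (1.5 equiv), −20 °C → rt
Reagents that add atoms: carbon dioxide, O=C=O
Why: After O-lithiation, bromine–lithium exchange at C8a gives aryllithium 10, whose addition to CO2 forms the C8a–C1 bond (the alkoxide is carbonated reversibly, 11); exact protonation gives 12, the Mitsunobu betaine turns the C3 hydroxyl into an alkoxyphosphonium ion, and the ortho-carboxylate oxygen displaces Ph3PO to form the O2–C3 bond, so both lactone oxygens come from CO2. The closest known reaction types are the halogen–lithium exchange/carboxylation of aryl bromides and the Mitsunobu lactonisation of hydroxy acids, run here in one flask. Ring B closes in a 6-exo-tet mode. The C3 stereocentre is controlled by SN2 inversion of the (S)-carbinol set in step 5, which gives (R). The step needs alkyl–oxygen closure (inversion) to beat acyl–oxygen lactonisation (retention), and direct SN2 to beat SN2', elimination and ionisation. The 2,6-disubstituted benzoic acid is sterically inhibited toward acyl substitution, only C3 can be reached in a six-membered ring (attack at the other dienyl positions would need 8- or 10-membered rings holding E alkenes), and low temperature with no excess acid should hold back ionisation of the dienylic centre.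

Step 7
Reactants: 13 (3R)-3-[(1E,3E)-heptadeca-1,3-dien-1-yl]-8-methoxyisochroman-1-one
Product: 14 (3R)-3-[(1E,3E)-heptadeca-1,3-dien-1-yl]-8-hydroxyisochroman-1-one (target)
Conditions: BCl3 (1 M in CH2Cl2, 1.5 equiv), CH2Cl2, −78 °C → −40 °C; aq NaHCO3
Reagents that add atoms: none
Why: Chelation-assisted Lewis acid ether cleavage: BCl3 binds between the lactone carbonyl and the peri methoxy oxygen, so chloride should remove only this methyl group at low temperature, before the dienylic C3–O2 bond or the diene reacts.

Compound list
1 | 2-bromo-3-methylanisole | COc1cccc(C)c1Br | starting material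
2 | 2-bromo-1-(bromomethyl)-3-methoxybenzene | COc1cccc(CBr)c1Br | intermediate
3 | tetradecanal | CCCCCCCCCCCCCC=O | starting material
4 | triethyl 4-phosphonocrotonate, ethyl (E)-4-(diethoxyphosphoryl)but-2-enoate | CCOC(=O)/C=C/CP(=O)(OCC)OCC | starting material
5 | ethyl (2E,4E)-octadeca-2,4-dienoate | CCCCCCCCCCCCC/C=C/C=C/C(=O)OCC | intermediate
6 | (2E,4E)-N-methoxy-N-methyloctadeca-2,4-dienamide | CCCCCCCCCCCCC/C=C/C=C/C(=O)N(C)OC | intermediate
7 | (2-bromo-3-methoxybenzyl)magnesium bromide | COc1cccc(C[Mg]Br)c1Br | intermediate (not isolated)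
8 | (3E,5E)-1-(2-bromo-3-methoxyphenyl)nonadeca-3,5-dien-2-one | CCCCCCCCCCCCC/C=C/C=C/C(=O)Cc1cccc(OC)c1Br | intermediate
9 | (2S,3E,5E)-1-(2-bromo-3-methoxyphenyl)nonadeca-3,5-dien-2-ol | CCCCCCCCCCCCC/C=C/C=C/[C@@H](O)Cc1cccc(OC)c1Br | intermediate
10 | lithium (2S,3E,5E)-1-(2-lithio-3-methoxyphenyl)nonadeca-3,5-dien-2-olate | CCCCCCCCCCCCC/C=C/C=C/[C@@H](O[Li])Cc1cccc(OC)c1[Li] | intermediate (not isolated)
11 | dilithium salt of 2-[(2S,3E,5E)-2-(carboxyoxy)nonadeca-3,5-dien-1-yl]-6-methoxybenzoic acid | CCCCCCCCCCCCC/C=C/C=C/[C@@H](OC(=O)O[Li])Cc1cccc(OC)c1C(=O)O[Li] | intermediate (not isolated)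
12 | 2-[(2S,3E,5E)-2-hydroxynonadeca-3,5-dien-1-yl]-6-methoxybenzoic acid | CCCCCCCCCCCCC/C=C/C=C/[C@@H](O)Cc1cccc(OC)c1C(=O)O | intermediate (not isolated)
13 | (3R)-3-[(1E,3E)-heptadeca-1,3-dien-1-yl]-8-methoxyisochroman-1-one | CCCCCCCCCCCCC/C=C/C=C/[C@H]1Cc2cccc(OC)c2C(=O)O1 | intermediate
14 | (3R)-3-[(1E,3E)-heptadeca-1,3-dien-1-yl]-8-hydroxyisochroman-1-one | CCCCCCCCCCCCC/C=C/C=C/[C@H]1Cc2cccc(O)c2C(=O)O1 | target

Total step count: 7. Longest linear sequence: 6 steps (steps 2 to 7, from tetradecanal); step 1 is a one-step side branch that joins at step 4.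

Steps most likely to fail

Step 6. The alkoxyphosphonium ion of the dienylic alcohol may ionise instead of being displaced directly, which would erode the configuration at C3 or lead to elimination towards a conjugated polyene. Acid-promoted acyl-type ring closure before activation would give the enantiomeric lactone. The fallback replaces alkyl–oxygen closure by acyl–oxygen closure with retention and sets out from 8. Reduction of 8 with the enantiomeric (S)-oxazaborolidine and catecholborane should give (2R,3E,5E)-1-(2-bromo-3-methoxyphenyl)nonadeca-3,5-dien-2-ol F1. Treatment with n-BuLi (2.1 equiv) and CO2 at −78 °C with a buffered NaH2PO4 work-up should give 2-[(2R,3E,5E)-2-hydroxynonadeca-3,5-dien-1-yl]-6-methoxybenzoic acid F2. Yamaguchi lactonisation (2,4,6-trichlorobenzoyl chloride, Et3N, THF; then DMAP, toluene) closes the ring with retention at C3, and the route is rejoined at 13.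

Step 7. Boron coordination to the chelated lactone may trigger heterolysis of the dienylic C3–O2 bond, with racemisation, chloride capture or migration of the diene. The fallback removes the methyl group before the lactone exists and sets out from 9. NaSEt (3 equiv) in DMF at 110 °C should give 2-bromo-3-[(2S,3E,5E)-2-hydroxynonadeca-3,5-dien-1-yl]phenol F3 under basic conditions that the dienol tolerates. The one-flask sequence of step 6, run with one more equivalent each of n-BuLi and MsOH, then passes through 2-hydroxy-6-[(2S,3E,5E)-2-hydroxynonadeca-3,5-dien-1-yl]benzoic acid F4. Mitsunobu closure of this acid should lead directly to 14, where the route is rejoined.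

Step 5. The catalyst may discriminate poorly between the dienyl group and the bulky arylmethyl group, giving low enantiomeric purity, and borane may add to the diene. The fallback replaces the asymmetric reduction by a kinetic resolution and sets out from 8. Luche reduction (NaBH4, CeCl3·7H2O, MeOH, −40 °C) should give racemic (3E,5E)-1-(2-bromo-3-methoxyphenyl)nonadeca-3,5-dien-2-ol F5. Sharpless kinetic resolution (Ti(OiPr)4, D-(−)-diisopropyl tartrate, t-BuOOH 0.6 equiv, 4 Å molecular sieves, CH2Cl2, −20 °C) should epoxidise the (R)-enantiomer at its allylic alkene to (2R,3R,4R,5E)-1-(2-bromo-3-methoxyphenyl)-3,4-epoxynonadec-5-en-2-ol F6. The unreacted (S)-alcohol is separated by chromatography, and the route is rejoined at 9.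

Further compounds
F1 | step 6 | (2R,3E,5E)-1-(2-bromo-3-methoxyphenyl)nonadeca-3,5-dien-2-ol | CCCCCCCCCCCCC/C=C/C=C/[C@H](O)Cc1cccc(OC)c1Br
F2 | step 6 | 2-[(2R,3E,5E)-2-hydroxynonadeca-3,5-dien-1-yl]-6-methoxybenzoic acid | CCCCCCCCCCCCC/C=C/C=C/[C@H](O)Cc1cccc(OC)c1C(=O)O
F3 | step 7 | 2-bromo-3-[(2S,3E,5E)-2-hydroxynonadeca-3,5-dien-1-yl]phenol | CCCCCCCCCCCCC/C=C/C=C/[C@@H](O)Cc1cccc(O)c1Br
F4 | step 7 | 2-hydroxy-6-[(2S,3E,5E)-2-hydroxynonadeca-3,5-dien-1-yl]benzoic acid | CCCCCCCCCCCCC/C=C/C=C/[C@@H](O)Cc1cccc(O)c1C(=O)O
F5 | step 5 | racemic (3E,5E)-1-(2-bromo-3-methoxyphenyl)nonadeca-3,5-dien-2-ol | CCCCCCCCCCCCC/C=C/C=C/C(O)Cc1cccc(OC)c1Br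
F6 | step 5 | (2R,3R,4R,5E)-1-(2-bromo-3-methoxyphenyl)-3,4-epoxynonadec-5-en-2-ol | CCCCCCCCCCCCC/C=C/[C@H]1O[C@@H]1[C@H](O)Cc1cccc(OC)c1Br
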